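Treat this flask as a ration, not a race: hold two amounts against each other, the X charged and the J charged.

the same everywhere: J 10 mM

|  | X | remark | time |
|---|---|---|---|
| green | 0.70 equiv | the very flask that is asked about, followed so far |  |
| flask | 0.700 equiv |  | 15 h |

- green (time / h: Q / %, J / %): 0.500: 15.2, 52.3; 1.50: 45.3, 15.2; 3.00: 64.8, 0; 5.00: 68.6, 0.1

(each reading ± 0.5 percentage points)

- as a solid, counted per litre of solution: J
- the numbers in the tables scatter with a standard deviation of 0.5 percentage points
- at the start none of J is in solution

* how much Q there is at 15 h, in percent of the J charged
* the change that raises the amount of Q at 15 h, in percent of the J charged most ("none" if none brings more than 2 percentage points) (Thursday's / Sunday's / Wednesday's / none)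
* amount of Q at 15 h, in percent of the J charged, after Sunday's

- Thursday's: doubling the dissolution coefficient of J, all else as stated
- Sunday's: doubling the amount of X, all else as stated
- Wednesday's: doubling the solubility of J, all else as stated

Take one Q per X, with X as the limiting reagent. The ratio of cX to cJ at the charge is then 70.0%, and this is the ceiling: Q in percent of the J charged when X stops it.

Test the ceiling on the green run, which is this flask so far. At 5.00 h Q reads 68.6%, just 1.4 percentage points under the ceiling. Yet 31.3% of the J charged reads neither as Q nor as J, more than that distance to the ceiling. The J column already reads 0% at 3.00 h.

So commit to the ceiling at 15 h. Thursday's doubling of the dissolution coefficient and Wednesday's doubling of the solubility leave the ratio unchanged, so expect no gain from either. Doubling X lifts the ratio to 1.40, and then J caps Q at 100%.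

The forecast gives 69.9%, picks Sunday's and puts that change at 99.5%. Its ground: “Faster dissolution or higher solubility cannot raise this ceiling; only more X can.”

The flask gives 70.0%. Sunday's change gives 96.7%, a gain of 27 points, against 0 points for Thursday's and 0 points for Wednesday's. At 15.0 h X stands at 0% of its charge, while G holds 25.8% of the J charged.

    2 J → D (k = 0.0940 /M/min)
    J ⇌ G, rate k2*(cs2 - [G]) while solid is left; crystals form when [G] > cs2 (solubility = 4.10 mM, k = 0.0720 /min)
    G + X → Q (k = 4.20 /M/min)

Now take a neighbour flask charged with 0.170 equiv of X. Its ratio gives a ceiling of 17.0%. That flask gives 17.0%, with X at 0% of its charge and 64% of the charged J still there at 15.0 h.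

(The data were generated by integration on assumed constants.)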